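The target is a meso 1,4-diketone in which each ring A (2,4-dihydroxyphenyl) carries hydroxyls on C2' and C4', ortho and para to C1', the ring carbon bonded to ketone carbon C1 or C4. This is the oxygen pattern a 1,1,3-trioxygenated butadiene imprints on an ethynyl ketone, so both rings A are disconnected together to a meso bis-ynone. One operation, a double Diels-Alder aromatisation, then creates both benzene rings and four C-C bonds under neutral conditions that leave the enolisable C2 and C3 alone. The precursor is meso-4,5-dibenzylocta-1,7-diyne-3,6-dione with the ring B phenols as triisopropylsilyl ethers, built from dimethyl acetylenedicarboxylate by carbocupration, benzylation and syn hydrogenation.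

Key step: step 8

Assumption: the two stereodescriptors encode the meso (2R,3S) diastereomer; ring A is each 2,4-dihydroxyphenyl ring, ring B each 4-hydroxyphenyl ring, and ring B is carried as silyl ether so that the last step needs only buffered fluoride and no Lewis acid meets the 1,4-diketone.

Step 1
Reactants: 1 4-(benzyloxy)benzyl chloride; 2 dimethyl acetylenedicarboxylate; 3 4-(benzyloxy)benzyl bromide
Product: 7 dimethyl (Z)-2,3-bis[4-(benzyloxy)benzyl]but-2-enedioate, via benzylmagnesium chloride reagent 4 (not isolated), via benzylcopper reagent 5 (not isolated), via syn alkenylcopper adduct 6 (not isolated)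
Conditions: Mg, THF, 0 °C; CuBr·SMe2, −40 °C; 2, −78 °C; then 3, DMPU, −78 → 0 °C
Reagents that add atoms: none
Why: Grignard formation and transmetalation give a benzylcopper reagent that should add syn across the acetylenedicarboxylate (carbocupration), and alkylation of the alkenylcopper with retention then leaves the two esters cis (Z); no stereocenter is formed.

Step 2
Reactants: 7 dimethyl (Z)-2,3-bis[4-(benzyloxy)benzyl]but-2-enedioate
Product: 8 dimethyl meso-(2R,3S)-2,3-bis(4-hydroxybenzyl)butanedioate
Conditions: H2 (5 bar), 10% Pd/C, EtOAc–MeOH, rt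
Reagents that add atoms: none
Why: Heterogeneous catalytic hydrogenation should deliver both hydrogens to one face of the Z alkene, which for two identical ends sets C2 and C3 as the meso pair, and the same palladium surface removes both benzyl ethers by hydrogenolysis.

Step 3
Reactants: 8 dimethyl meso-(2R,3S)-2,3-bis(4-hydroxybenzyl)butanedioate
Product: 9 dimethyl meso-(2R,3S)-2,3-bis[4-(triisopropylsilyloxy)benzyl]butanedioate
Conditions: TIPSCl, imidazole, DMF, rt
Reagents that add atoms: chlorotriisopropylsilane, CC(C)[Si](Cl)(C(C)C)C(C)C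
Why: Imidazole-promoted silyl ether formation on the two phenols installs a group that should tolerate aluminium amides, Grignard reagents and dilute acid and that leaves later with buffered fluoride.

Step 4
Reactants: 9 dimethyl meso-(2R,3S)-2,3-bis[4-(triisopropylsilyloxy)benzyl]butanedioate
Product: 10 meso-(2R,3S)-N,N'-dimethoxy-N,N'-dimethyl-2,3-bis[4-(triisopropylsilyloxy)benzyl]butanediamide
Conditions: MeNHOMe·HCl, AlMe3, CH2Cl2, 0 → 40 °C
Reagents that add atoms: N,O-dimethylhydroxylamine hydrochloride, CNOC.Cl
Why: Weinreb amide formation by aminolysis of the esters with the aluminium amide made in the flask is a non-basic acyl substitution, so the meso centres next to the carbonyls should not epimerise.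

Step 5
Reactants: 10 meso-(2R,3S)-N,N'-dimethoxy-N,N'-dimethyl-2,3-bis[4-(triisopropylsilyloxy)benzyl]butanediamide; 11 ethynylmagnesium bromide
Product: 13 meso-4,5-bis[4-(triisopropylsilyloxy)benzyl]octa-1,7-diyne-3,6-dione, via bis(magnesium hemiaminal) chelate 12 (not isolated)
Conditions: 11 (6 equiv), THF, 0 °C → rt; inverse quench into cold aq. NaHSO4
Reagents that add atoms: none
Why: Weinreb ketone synthesis, in which each amide should take up one alkynyl Grignard to give a stable magnesium chelate that collapses to the ynone only on the acidic inverse quench, which also protonates the freed amine before it can add to the ynone.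

Step 6
Reactants: 14 methyl acetoacetate
Product: 15 methyl 3-(trimethylsilyloxy)but-2-enoate (mixture of alkene isomers, geometry of no consequence)
Conditions: TMSCl, Et3N, hexane, rt
Reagents that add atoms: chlorotrimethylsilane, C[Si](C)(C)Cl
Why: Silyl enol ether formation by O-silylation of the enol of the beta-keto ester with a silyl chloride and an amine base.

Step 7
Reactants: 15 methyl 3-(trimethylsilyloxy)but-2-enoate
Product: 17 (1Z)-1-methoxy-1,3-bis(trimethylsilyloxy)buta-1,3-diene, via lithium dienolate 16 (not isolated)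
Conditions: LiN(iPr)2, THF, −78 °C; TMSCl, −78 → 0 °C
Reagents that add atoms: chlorotrimethylsilane, C[Si](C)(C)Cl
Why: Kinetic gamma-deprotonation should give the extended ester dienolate, which is trapped on oxygen by the silyl chloride (silyl ketene acetal formation) to give the 1,1,3-trioxygenated diene.

Step 8
Reactants: 13 meso-4,5-bis[4-(triisopropylsilyloxy)benzyl]octa-1,7-diyne-3,6-dione; 17 (1Z)-1-methoxy-1,3-bis(trimethylsilyloxy)buta-1,3-diene
Product: 20 meso-1,4-bis(2,4-dihydroxyphenyl)-2,3-bis[4-(triisopropylsilyloxy)benzyl]butane-1,4-dione, via bis(cyclohexadiene ketal) cycloadduct 18 (not isolated), via ring A tetrakis(trimethylsilyl) ether 19 (not isolated)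
Conditions: 17 (5 equiv), toluene, 0 → 40 °C; then 0.5 M HCl, THF, 0 °C
Reagents that add atoms: none
Why: Each ethynyl ketone of 13 is a strongly polarised dienophile and 17 a very electron-rich diene, so a thermal [4+2] cycloaddition, concerted but highly asynchronous, should take place at both ends: the bond from the unsubstituted CH2 terminus of the diene to the terminal alkyne carbon leads, and the bond from the ketene acetal carbon to the alkyne carbon next to the ketone follows. The closest known reaction type is the Diels-Alder aromatisation of 1,1,3-trioxygenated butadienes with acetylenic ketones and esters, which delivers 2,4-dioxygenated aryl carbonyl compounds. Each ring A closes as a six-membered carbocycle from four diene carbons and the two alkyne carbons (in the stepwise limit a Mukaiyama-Michael addition followed by 6-exo-trig capture of the oxocarbenium carbon by the allenolate carbon) to give the cyclohexa-1,4-diene ketal 18, which aromatises by expelling methanol to the silyl ethers 19; cold dilute acid then cleaves the four trimethylsilyl ethers, and any ketal that survived loses its silyl group first and then methanol, so the oxygen stays on the ring, while the hindered triisopropylsilyl ethers of ring B are kept. No stereocenter is formed in the product: the ketal carbons of 18 are transient, and C2 and C3 of the chain (set in step 2) are not touched because no base, Lewis acid or organometallic reagent is present. The step needs one regiochemistry per ring, secured by the matched polarisation of the partners (largest HOMO coefficient on the diene CH2, largest LUMO coefficient on the alkyne terminus beta to the ketone), which places the ketal oxygen ortho and the 3-silyloxy oxygen para to the acyl carbon. It also needs chemoselectivity, secured by the ynones being the only electron-poor pi systems in 13.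

Step 9
Reactants: 20 meso-1,4-bis(2,4-dihydroxyphenyl)-2,3-bis[4-(triisopropylsilyloxy)benzyl]butane-1,4-dione
Product: 21 meso-(2R,3S)-1,4-bis(2,4-dihydroxyphenyl)-2,3-bis(4-hydroxybenzyl)butane-1,4-dione (CNP0406969.1)
Conditions: TBAF, AcOH, THF, 0 °C
Reagents that add atoms: none
Why: Fluoride-mediated cleavage of the two aryl silyl ethers, buffered with acetic acid so that the phenoxides are protonated at once and C2 and C3 are not exposed to base or to acid strong enough for Paal-Knorr furan formation.

Compound list
1 | 4-(benzyloxy)benzyl chloride | ClCc1ccc(OCc2ccccc2)cc1 | starting material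
2 | dimethyl acetylenedicarboxylate | COC(=O)C#CC(=O)OC | starting material
3 | 4-(benzyloxy)benzyl bromide | BrCc1ccc(OCc2ccccc2)cc1 | starting material
4 | [4-(benzyloxy)benzyl]magnesium chloride | Cl[Mg]Cc1ccc(OCc2ccccc2)cc1 | intermediate
5 | [4-(benzyloxy)benzyl]copper (as its magnesium halide and dimethyl sulfide complex) | [Cu]Cc1ccc(OCc2ccccc2)cc1 | intermediate
6 | dimethyl 2-[4-(benzyloxy)benzyl]-3-cupriobut-2-enedioate, benzyl and copper cis, esters cis | COC(=O)/C([Cu])=C(/Cc1ccc(OCc2ccccc2)cc1)C(=O)OC | intermediate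
7 | dimethyl (Z)-2,3-bis[4-(benzyloxy)benzyl]but-2-enedioate | COC(=O)/C(Cc1ccc(OCc2ccccc2)cc1)=C(/Cc1ccc(OCc2ccccc2)cc1)C(=O)OC | intermediate
8 | dimethyl meso-(2R,3S)-2,3-bis(4-hydroxybenzyl)butanedioate | COC(=O)[C@@H](Cc1ccc(O)cc1)[C@@H](Cc1ccc(O)cc1)C(=O)OC | intermediate
9 | dimethyl meso-(2R,3S)-2,3-bis[4-(triisopropylsilyloxy)benzyl]butanedioate | COC(=O)[C@@H](Cc1ccc(O[Si](C(C)C)(C(C)C)C(C)C)cc1)[C@@H](Cc1ccc(O[Si](C(C)C)(C(C)C)C(C)C)cc1)C(=O)OC | intermediate
10 | meso-(2R,3S)-N,N'-dimethoxy-N,N'-dimethyl-2,3-bis[4-(triisopropylsilyloxy)benzyl]butanediamide | CON(C)C(=O)[C@@H](Cc1ccc(O[Si](C(C)C)(C(C)C)C(C)C)cc1)[C@@H](Cc1ccc(O[Si](C(C)C)(C(C)C)C(C)C)cc1)C(=O)N(C)OC | intermediate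
11 | ethynylmagnesium bromide | C#C[Mg]Br | starting material
12 | bis(bromomagnesium) alkoxide of 3,6-bis[methoxy(methyl)amino]-4,5-bis[4-(triisopropylsilyloxy)benzyl]octa-1,7-diyne-3,6-diol, meso at C4 and C5, carbinol carbons unassigned | C#CC(O[Mg]Br)(N(C)OC)[C@@H](Cc1ccc(O[Si](C(C)C)(C(C)C)C(C)C)cc1)[C@@H](Cc1ccc(O[Si](C(C)C)(C(C)C)C(C)C)cc1)C(O[Mg]Br)(N(C)OC)C#C | intermediate
13 | meso-(4R,5S)-4,5-bis[4-(triisopropylsilyloxy)benzyl]octa-1,7-diyne-3,6-dione | C#CC(=O)[C@@H](Cc1ccc(O[Si](C(C)C)(C(C)C)C(C)C)cc1)[C@@H](Cc1ccc(O[Si](C(C)C)(C(C)C)C(C)C)cc1)C(=O)C#C | intermediate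
14 | methyl acetoacetate | COC(=O)CC(C)=O | starting material
15 | methyl 3-(trimethylsilyloxy)but-2-enoate (mixture of alkene isomers) | COC(=O)C=C(C)O[Si](C)(C)C | intermediate
16 | lithium (1E)-1-methoxy-3-(trimethylsilyloxy)buta-1,3-dien-1-olate | CO/C(O[Li])=C/C(=C)O[Si](C)(C)C | intermediate
17 | (1Z)-1-methoxy-1,3-bis(trimethylsilyloxy)buta-1,3-diene | CO/C(O[Si](C)(C)C)=C/C(=C)O[Si](C)(C)C | intermediate
18 | 1,4-bis[6-methoxy-4,6-bis(trimethylsilyloxy)cyclohexa-1,4-dien-1-yl]-2,3-bis[4-(triisopropylsilyloxy)benzyl]butane-1,4-dione, meso at C2 and C3, ketal carbons unassigned | O=C(C1=CCC(O[Si](C)(C)C)=CC1(OC)O[Si](C)(C)C)[C@@H](Cc1ccc(O[Si](C(C)C)(C(C)C)C(C)C)cc1)[C@@H](Cc1ccc(O[Si](C(C)C)(C(C)C)C(C)C)cc1)C(=O)C1=CCC(O[Si](C)(C)C)=CC1(OC)O[Si](C)(C)C | intermediate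
19 | meso-1,4-bis[2,4-bis(trimethylsilyloxy)phenyl]-2,3-bis[4-(triisopropylsilyloxy)benzyl]butane-1,4-dione | O=C(c1ccc(O[Si](C)(C)C)cc1O[Si](C)(C)C)[C@@H](Cc1ccc(O[Si](C(C)C)(C(C)C)C(C)C)cc1)[C@@H](Cc1ccc(O[Si](C(C)C)(C(C)C)C(C)C)cc1)C(=O)c1ccc(O[Si](C)(C)C)cc1O[Si](C)(C)C | intermediate
20 | meso-(2R,3S)-1,4-bis(2,4-dihydroxyphenyl)-2,3-bis[4-(triisopropylsilyloxy)benzyl]butane-1,4-dione | O=C(c1ccc(O)cc1O)[C@@H](Cc1ccc(O[Si](C(C)C)(C(C)C)C(C)C)cc1)[C@@H](Cc1ccc(O[Si](C(C)C)(C(C)C)C(C)C)cc1)C(=O)c1ccc(O)cc1O | intermediate
21 | meso-(2R,3S)-1,4-bis(2,4-dihydroxyphenyl)-2,3-bis(4-hydroxybenzyl)butane-1,4-dione | O=C(c1ccc(O)cc1O)[C@@H](Cc1ccc(O)cc1)[C@@H](Cc1ccc(O)cc1)C(=O)c1ccc(O)cc1O | target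

Total step count: 9. Longest linear sequence: 7 steps (steps 1, 2, 3, 4, 5, 8, 9); steps 6 and 7 make the diene in a side branch.

Steps most likely to fail

Step 8. The second cycloaddition may stall at the hindered, alpha-branched ynone. The addition may also stop at the Michael stage without ring closure, or the ketal may aromatise by loss of silanol instead of methanol, leaving an ortho methyl ether. The fallback brings rings A in intact instead of building them. It sets out from 10 and returns at 20. 4-Bromoresorcinol is benzylated (BnBr, K2CO3, DMF) to 2,4-bis(benzyloxy)-1-bromobenzene F1. Bromine-lithium exchange (n-BuLi, THF, −78 °C) gives 2,4-bis(benzyloxy)phenyllithium F2, which is added in excess to 10 (THF, −78 °C, then aq. NH4Cl) to give meso-1,4-bis[2,4-bis(benzyloxy)phenyl]-2,3-bis[4-(triisopropylsilyloxy)benzyl]butane-1,4-dione F3. Hydrogenolysis (H2, Pd/C, EtOAc, rt) removes the four benzyl ethers and gives 20.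

Step 1. Capture of the ester-stabilised alkenylcopper by the benzylic bromide may be slow, so that the adduct equilibrates through its copper allenoate form and the Z geometry is lost. Wurtz coupling during Grignard formation may also consume the benzyl chloride. The fallback makes both C-C bonds by cross-coupling on a preformed Z alkene. It sets out from 1 and returns at 7. Zinc insertion (Zn, LiCl, THF, rt) converts 1 into 4-(benzyloxy)benzylzinc chloride F4. Dibromomaleic acid is esterified (MeOH, H2SO4, reflux; Fischer esterification) to dimethyl (Z)-2,3-dibromobut-2-enedioate F5. Twofold Negishi coupling of F5 with F4 (Pd(PPh3)4, THF, 50 °C), with retention of alkene geometry, gives 7.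

Step 2. On palladium the double bond may migrate into the benzylic position before it is reduced, which would erode the meso outcome; reduction of the crowded tetrasubstituted alkene may also stay incomplete. The fallback hydrogenates a ring-locked, planar substrate in which the endocyclic alkene is the stable isomer. It sets out from 7 and returns at 8. Saponification and acidification (LiOH, THF–H2O; then HCl) give 3,4-bis[4-(benzyloxy)benzyl]furan-2,5-dione F6, the anhydride closing spontaneously. Hydrogenation (H2, Pd/C, EtOAc) adds to one face of the ring and cleaves the benzyl ethers to give cis-3,4-bis(4-hydroxybenzyl)oxolane-2,5-dione F7. Acid-catalysed methanolysis and esterification (MeOH, HCl from AcCl, 50 °C) give 8.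

Further compounds
F1 | step 8 | 2,4-bis(benzyloxy)-1-bromobenzene | Brc1ccc(OCc2ccccc2)cc1OCc1ccccc1
F2 | step 8 | 2,4-bis(benzyloxy)phenyllithium | [Li]c1ccc(OCc2ccccc2)cc1OCc1ccccc1
F3 | step 8 | meso-1,4-bis[2,4-bis(benzyloxy)phenyl]-2,3-bis[4-(triisopropylsilyloxy)benzyl]butane-1,4-dione | O=C(c1ccc(OCc2ccccc2)cc1OCc1ccccc1)[C@@H](Cc1ccc(O[Si](C(C)C)(C(C)C)C(C)C)cc1)[C@@H](Cc1ccc(O[Si](C(C)C)(C(C)C)C(C)C)cc1)C(=O)c1ccc(OCc2ccccc2)cc1OCc1ccccc1
F4 | step 1 | 4-(benzyloxy)benzylzinc chloride | Cl[Zn]Cc1ccc(OCc2ccccc2)cc1
F5 | step 1 | dimethyl (Z)-2,3-dibromobut-2-enedioate | COC(=O)/C(Br)=C(/Br)C(=O)OC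
F6 | step 2 | 3,4-bis[4-(benzyloxy)benzyl]furan-2,5-dione | O=C1OC(=O)C(Cc2ccc(OCc3ccccc3)cc2)=C1Cc1ccc(OCc2ccccc2)cc1
F7 | step 2 | cis-3,4-bis(4-hydroxybenzyl)oxolane-2,5-dione (meso) | O=C1OC(=O)[C@H](Cc2ccc(O)cc2)[C@@H]1Cc1ccc(O)cc1
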